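## Retrosynthetic overview
1. The C5=CBr2 unit comes from a 5-methyl-4-bromobutenolide: C5 bromination and loss of HBr, then two cycles of Br2 addition and HBr loss. The acetate comes from the free carbinol.
2. The propyl chain comes from an allyl group by selective hydrogenation. C1′–C2′ is the key bond, made by reagent-controlled asymmetric allylboration of a 4-bromo-3-formylbutenolide, which sets (R)-C1′.
3. The 4-bromo-3-formylbutenolide comes from (S)-5-methyltetronic acid by C3 aminomethylenation, then deoxybromination and hydrolysis. C4–Br is therefore in place before the carbinol exists.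
4. Ring order: the only ring, the butenolide, is formed first, by Dieckmann closure of O-acetyl ethyl (S)-lactate.

Assumption: CIP analysis of the given SMILES gives (R) at the acetoxy carbon (O > ring C3 > CH2 > H); the C5 stereocentre carried over from lactate is sacrificial.

## Route

Step 1
Reactants: 1 ethyl (S)-lactate; 2 acetic anhydride
Product: 3 ethyl (2S)-2-(acetyloxy)propanoate
Conditions: Ac2O (1.1 equiv), DMAP (1 mol %), neat, rt
Reagents that add atoms: acetic anhydride, CC(=O)OC(C)=O
Why: DMAP-catalysed O-acylation of the secondary alcohol, which leaves the lactate stereocentre untouched.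

Step 2
Reactants: 3 ethyl (2S)-2-(acetyloxy)propanoate
Product: 4 (5S)-4-hydroxy-5-methylfuran-2(5H)-one ((S)-5-methyltetronic acid)
Conditions: LiN(SiMe3)2 (2.2 equiv), THF, −78 °C → 0 °C; 2 M HCl
Reagents that add atoms: none
Why: Dieckmann-type (intramolecular Claisen) condensation of the acetate enolate onto the ethyl ester closes the ring, the second equivalent of base holds the product as its tetronate, and C5 keeps the lactate (S) configuration.

Step 3
Reactants: 4 (S)-5-methyltetronic acid; 5 N,N-dimethylformamide dimethyl acetal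
Product: 6 (5S)-3-[(dimethylamino)methylidene]-5-methylfuran-2,4(3H,5H)-dione (C=C geometry not fixed)
Conditions: Me2NCH(OMe)2 (1.1 equiv), toluene, rt → 40 °C
Reagents that add atoms: N,N-dimethylformamide dimethyl acetal, COC(OC)N(C)C
Why: Knoevenagel-type aminomethylenation of the strongly nucleophilic C3 installs the future C1′ under neutral conditions, before any halogenating agent is present.

Step 4
Reactants: 6 enaminone
Product: 8 (5S)-4-bromo-5-methyl-2-oxo-2,5-dihydrofuran-3-carbaldehyde, via bromoiminium bromide 7 (not isolated)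
Conditions: (COBr)2 (1.2 equiv), CH2Cl2, 0 °C → rt; then ice-water, 0 °C
Reagents that add atoms: oxalyl bromide, O=C(Br)C(=O)Br; water, O
Why: Vilsmeier–Arnold-type deoxybromination, in which the vinylogous amide oxygen is acylated, bromide displaces it at C4 to give the 3-bromopropeniminium salt, and cold acidic hydrolysis of the iminium carbon frees the β-bromo enal while the amine stays protonated.

Step 5
Reactants: 8 bromo aldehyde; 9 allylmagnesium bromide; 10 (+)-B-methoxydiisopinocampheylborane ((+)-Ipc2BOMe, (−)-α-pinene series)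
Product: 13 (5S)-4-bromo-3-[(1R)-1-hydroxybut-3-en-1-yl]-5-methylfuran-2(5H)-one, via allylborane 11 (not isolated), via borinate 12 (not isolated)
Conditions: 9 (0.95 equiv) + 10, Et2O, 0 °C → rt; pentane, Mg(OMe)Br filtered off; 8, Et2O–CH2Cl2, −78 °C; then pH 7 phosphate buffer, MeOH, 30% H2O2, 0 °C → rt
Reagents that add atoms: allylmagnesium bromide, C=CC[Mg]Br
Why: Brown asymmetric allylboration (carbonyl allylation) through a closed chair transition state, in which the (−)-α-pinene-derived Ipc ligands deliver allyl to the Re face of the aldehyde (the sense known for benzaldehyde and enals) and set C1′ as (R), while the non-basic, salt-free reagent spares the vinylogous acyl bromide and the acidic C5–H.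

Step 6
Reactants: 13 homoallylic alcohol
Product: 14 (5S)-4-bromo-3-[(1R)-1-hydroxybutyl]-5-methylfuran-2(5H)-one
Conditions: H2 (1 atm), RhCl(PPh3)3 (5 mol %), toluene, rt
Reagents that add atoms: none
Why: Homogeneous hydrogenation reduces only the unhindered monosubstituted alkene and leaves the tetrasubstituted electron-poor bromoalkene, the C–Br bond and both stereocentres intact.

Step 7
Reactants: 14 alcohol; 2 acetic anhydride
Product: 15 (1R)-1-[(5S)-4-bromo-5-methyl-2-oxo-2,5-dihydrofuran-3-yl]butyl acetate
Conditions: Ac2O (1.5 equiv), Sc(OTf)3 (1 mol %), MeCN, −20 °C → 0 °C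
Reagents that add atoms: acetic anhydride, CC(=O)OC(C)=O
Why: Lewis-acid-catalysed O-acetylation proceeds with retention because the C1′–O bond is never broken, and the absence of base avoids C5 deprotonation followed by vinylogous E1cB loss of acetate.

Step 8
Reactants: 15 acetate
Product: 17 (1R)-1-(4-bromo-5-methylidene-2-oxo-2,5-dihydrofuran-3-yl)butyl acetate, via 5-bromolactone 16 (not isolated)
Conditions: NBS (1.05 equiv), AIBN (5 mol %), PhCF3, reflux; filter, concentrate; Et3N (1.2 equiv), CH2Cl2, 0 °C
Reagents that add atoms: none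
Why: Wohl–Ziegler bromination selects the tertiary C5–H, whose radical is α-oxygenated and delocalised over the enoate (the selectivity seen for 3-alkylbutenolides), and dehydrobromination of the labile tertiary bromide gives the exocyclic methylene without touching C1′.

Step 9
Reactants: 17 5-methylidene butenolide
Product: 19 (1R)-1-[(5Z)-4-bromo-5-(bromomethylidene)-2-oxo-2,5-dihydrofuran-3-yl]butyl acetate, via bromine adduct 18 (not isolated)
Conditions: Br2 (1.05 equiv), CH2Cl2, 0 °C, dark; then Et3N (1.1 equiv), 0 °C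
Reagents that add atoms: bromine, BrBr
Why: Electrophilic bromine addition to the enol-ester-type exocyclic alkene followed by dehydrobromination gives the Z isomer, with bromine turned away from C4–Br, and this geometry is erased in the next step.

Step 10
Reactants: 19 (Z)-bromomethylidene butenolide
Product: 21 (1R)-1-[4-bromo-5-(dibromomethylidene)-2-oxo-2,5-dihydrofuran-3-yl]butyl acetate (target), via bromine adduct 20 (not isolated)
Conditions: Br2 (1.3 equiv), CH2Cl2, rt → 40 °C, dark; evaporate excess Br2; Et3N (1.1 equiv), CH2Cl2, 0 °C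
Reagents that add atoms: bromine, BrBr
Why: A second bromine addition and dehydrobromination cycle, in which the CHBr2 hydrogen is the only one next to the tertiary C5–Br, so elimination can give only the dibromomethylidene lactone, and C1′ stays (R).

## Compound list
1 | ethyl (2S)-2-hydroxypropanoate (ethyl (S)-lactate) | C[C@H](O)C(=O)OCC | starting material
2 | acetic anhydride | CC(=O)OC(C)=O | starting material
3 | ethyl (2S)-2-(acetyloxy)propanoate | C[C@H](OC(C)=O)C(=O)OCC | intermediate
4 | (5S)-4-hydroxy-5-methylfuran-2(5H)-one | C[C@@H]1OC(=O)C=C1O | intermediate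
5 | N,N-dimethylformamide dimethyl acetal | COC(OC)N(C)C | starting material
6 | (5S)-3-[(dimethylamino)methylidene]-5-methylfuran-2,4(3H,5H)-dione | C[C@@H]1OC(=O)C(=CN(C)C)C1=O | intermediate
7 | N-{[(5S)-4-bromo-5-methyl-2-oxo-2,5-dihydrofuran-3-yl]methylidene}-N-methylmethanaminium bromide | C[C@@H]1OC(=O)C(C=[N+](C)C)=C1Br.[Br-] | intermediate
8 | (5S)-4-bromo-5-methyl-2-oxo-2,5-dihydrofuran-3-carbaldehyde | C[C@@H]1OC(=O)C(C=O)=C1Br | intermediate
9 | allylmagnesium bromide | C=CC[Mg]Br | starting material
10 | (+)-B-methoxydiisopinocampheylborane ((−)-α-pinene series) | COB([C@H]1C[C@H]2C[C@@H]([C@@H]1C)C2(C)C)[C@H]1C[C@H]2C[C@@H]([C@@H]1C)C2(C)C | starting material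
11 | B-allyldiisopinocampheylborane ((−)-α-pinene series) | C=CCB([C@H]1C[C@H]2C[C@@H]([C@@H]1C)C2(C)C)[C@H]1C[C@H]2C[C@@H]([C@@H]1C)C2(C)C | intermediate
12 | diisopinocampheylborinate ester of 13 | C=CC[C@@H](OB([C@H]1C[C@H]2C[C@@H]([C@@H]1C)C2(C)C)[C@H]1C[C@H]2C[C@@H]([C@@H]1C)C2(C)C)C1=C(Br)[C@H](C)OC1=O | intermediate
13 | (5S)-4-bromo-3-[(1R)-1-hydroxybut-3-en-1-yl]-5-methylfuran-2(5H)-one | C=CC[C@@H](O)C1=C(Br)[C@H](C)OC1=O | intermediate
14 | (5S)-4-bromo-3-[(1R)-1-hydroxybutyl]-5-methylfuran-2(5H)-one | CCC[C@@H](O)C1=C(Br)[C@H](C)OC1=O | intermediate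
15 | (1R)-1-[(5S)-4-bromo-5-methyl-2-oxo-2,5-dihydrofuran-3-yl]butyl acetate | CCC[C@@H](OC(C)=O)C1=C(Br)[C@H](C)OC1=O | intermediate
16 | (1R)-1-(4,5-dibromo-5-methyl-2-oxo-2,5-dihydrofuran-3-yl)butyl acetate (C5 epimers) | CCC[C@@H](OC(C)=O)C1=C(Br)C(C)(Br)OC1=O | intermediate
17 | (1R)-1-(4-bromo-5-methylidene-2-oxo-2,5-dihydrofuran-3-yl)butyl acetate | CCC[C@@H](OC(C)=O)C1=C(Br)C(=C)OC1=O | intermediate
18 | (1R)-1-[4,5-dibromo-5-(bromomethyl)-2-oxo-2,5-dihydrofuran-3-yl]butyl acetate (C5 epimers) | CCC[C@@H](OC(C)=O)C1=C(Br)C(Br)(CBr)OC1=O | intermediate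
19 | (1R)-1-[(5Z)-4-bromo-5-(bromomethylidene)-2-oxo-2,5-dihydrofuran-3-yl]butyl acetate | CCC[C@@H](OC(C)=O)C1=C(Br)/C(=C/Br)OC1=O | intermediate
20 | (1R)-1-[4,5-dibromo-5-(dibromomethyl)-2-oxo-2,5-dihydrofuran-3-yl]butyl acetate (C5 epimers) | CCC[C@@H](OC(C)=O)C1=C(Br)C(Br)(C(Br)Br)OC1=O | intermediate
21 | (1R)-1-[4-bromo-5-(dibromomethylidene)-2-oxo-2,5-dihydrofuran-3-yl]butyl acetate | CCC[C@@H](OC(C)=O)C1=C(Br)C(=C(Br)Br)OC1=O | target

## Step count and risks
Total steps: 10. Longest linear sequence: 10 (from ethyl (S)-lactate).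

**Step 4.** Water may attack C4 instead of the iminium carbon and return 6, or bromide may be lost. The fallback sets out from 6 and comes back at 8. Oxalyl chloride in CH2Cl2 converts 6 into the sturdier chloroiminium chloride F1. Ice-water hydrolysis then gives (5S)-4-chloro-5-methyl-2-oxo-2,5-dihydrofuran-3-carbaldehyde F2. Only after that is the halogen exchanged, by addition–elimination on this doubly activated vinylogous acyl chloride with Me3SiBr in MeCN. The stronger Si–Cl bond drives the exchange and gives 8.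

**Step 5.** The face selectivity or the work-up tolerance of this very electrophilic aldehyde may disappoint. In the main route the minor C1′ epimer is a diastereomer, because of (S)-C5, and can be removed by chromatography at 13–15. The fallback sets out from 8 and comes back at 15.
- A non-selective Barbier allylation (In powder, allyl bromide, THF–water, rt) gives the C1′-epimeric homoallylic alcohol F3.
- Hydrogenation as in step 6 gives the C1′-epimeric butyl carbinol F4.
- Burkholderia cepacia lipase with vinyl acetate in MTBE at 30 °C acetylates the (1′R) epimer, which Kazlauskas' rule predicts to be the fast-reacting one (large group = ring, medium group = propyl). This gives 15 directly.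
- The unreacted (1′S,5S)-alcohol F5 is removed by chromatography.

**Step 8.** Radical bromination may compete at C1′–H, or the product may brominate further. The fallback sets out from 14 and comes back at 17. It replaces radical chemistry by ionic chemistry on a substrate whose C1′ oxygen is a poor leaving group.
- TBSOTf (2.2 equiv) and Et3N in CH2Cl2 at 0 °C give the bis-silylated 2-silyloxyfuran F6.
- NBS in THF at −78 °C brominates its C5 to give the 5-bromo TBS ether F7.
- Et3N at 0 °C gives the 5-methylidene TBS ether F8.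
- Aqueous HF in MeCN at 0 °C frees the 5-methylidene alcohol F9.
- Ac2O with Sc(OTf)3, as in step 7, gives 17.

## Further compounds
F1 | step 4 | N-{[(5S)-4-chloro-5-methyl-2-oxo-2,5-dihydrofuran-3-yl]methylidene}-N-methylmethanaminium chloride | C[C@@H]1OC(=O)C(C=[N+](C)C)=C1Cl.[Cl-]
F2 | step 4 | (5S)-4-chloro-5-methyl-2-oxo-2,5-dihydrofuran-3-carbaldehyde | C[C@@H]1OC(=O)C(C=O)=C1Cl
F3 | step 5 | (5S)-4-bromo-3-(1-hydroxybut-3-en-1-yl)-5-methylfuran-2(5H)-one (C1′ epimers) | C=CCC(O)C1=C(Br)[C@H](C)OC1=O
F4 | step 5 | (5S)-4-bromo-3-(1-hydroxybutyl)-5-methylfuran-2(5H)-one (C1′ epimers) | CCCC(O)C1=C(Br)[C@H](C)OC1=O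
F5 | step 5 | (5S)-4-bromo-3-[(1S)-1-hydroxybutyl]-5-methylfuran-2(5H)-one | CCC[C@H](O)C1=C(Br)[C@H](C)OC1=O
F6 | step 8 | {[4-bromo-3-[(1R)-1-(tert-butyldimethylsilyloxy)butyl]-5-methylfuran-2-yl]oxy}(tert-butyl)dimethylsilane | CCC[C@@H](O[Si](C)(C)C(C)(C)C)c1c(Br)c(C)oc1O[Si](C)(C)C(C)(C)C
F7 | step 8 | 4,5-dibromo-3-[(1R)-1-(tert-butyldimethylsilyloxy)butyl]-5-methylfuran-2(5H)-one (C5 epimers) | CCC[C@@H](O[Si](C)(C)C(C)(C)C)C1=C(Br)C(C)(Br)OC1=O
F8 | step 8 | 4-bromo-3-[(1R)-1-(tert-butyldimethylsilyloxy)butyl]-5-methylidenefuran-2(5H)-one | CCC[C@@H](O[Si](C)(C)C(C)(C)C)C1=C(Br)C(=C)OC1=O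
F9 | step 8 | 4-bromo-3-[(1R)-1-hydroxybutyl]-5-methylidenefuran-2(5H)-one | CCC[C@@H](O)C1=C(Br)C(=C)OC1=O
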